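**Plan**

- Retrosynthesis: remove the 7-O-methyl group; open ring A at C6–C7 (Claisen) to a 2,3,6-trisubstituted 4-pyranone; cut its ester arm at C8–C8a; split the pyranone at O1–C2 and C4–C4a into an aroylketene and a vinylogous amide.
- Forward order: ring C (the pyranone, with ring B attached) is built first from 2,3-dimethoxybenzoic acid; the C7–C8 arm is then joined to the one free electrophilic pyranone carbon; ring A is closed last; one O-methylation finishes.
- Enabling feature: ring A is a folded poly-β-carbonyl chain, with oxygen on C5, C7 and C8a in 1,3-relationship plus the extra methoxy on C8. The 3-acetyl group (C5, C6) and the ester arm (C8, C7) of the pyranone therefore need only the C6–C7 bond, and the ring oxygen already on C8a fixes the 8-methoxy (not 6-methoxy) fusion.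
- Stereochemistry: the target has no stereocentre; the single centre of the Claisen substrate (C8) is carried as the racemate and disappears on aromatisation.

Key step: step 5

Remark: the acyl Meldrum's acid is drawn as its chelated enol; the enaminotrione and the ketene acetal may be E/Z mixtures and the silyl 2H-pyran a diastereomer mixture; none of this geometry survives ring A formation.

**Step 1**
Reactants: 1 2,3-dimethoxybenzoic acid; 2 2,2-dimethyl-1,3-dioxane-4,6-dione (Meldrum's acid)
Product: 3 5-[(2,3-dimethoxyphenyl)(hydroxy)methylidene]-2,2-dimethyl-1,3-dioxane-4,6-dione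
Conditions: N,N'-dicyclohexylcarbodiimide, 4-(dimethylamino)pyridine, CH2Cl2, 0 °C to rt
Reagents that add atoms: none
Why: Carbodiimide-mediated (Steglich-type) C-acylation of the highly acidic Meldrum's acid through the acylpyridinium ion is the standard entry to 5-acyl Meldrum's acids, which rest as the chelated enol.

**Step 2**
Reactants: 3 5-[(2,3-dimethoxyphenyl)(hydroxy)methylidene]-2,2-dimethyl-1,3-dioxane-4,6-dione; 4 (E)-4-(dimethylamino)but-3-en-2-one
Product: 7 3-acetyl-6-(2,3-dimethoxyphenyl)-4H-pyran-4-one, via aroylketene 5 (not isolated), via enaminotrione 6 (not isolated)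
Conditions: PhMe, 110 °C, N2 sweep; then CH3CO2H, 60 °C
Reagents that add atoms: none
Why: Thermal retro-hetero-Diels–Alder fragmentation of 3 should release aroylketene 5, which C-acylates the nucleophilic α-carbon of vinylogous amide 4; in adduct 6 the aroyl enol oxygen then adds to the aminomethylidene carbon and dimethylamine is eliminated (acylketene–enaminone annulation), so ring C forms with the acetyl group on C3 and the neighbouring C2 left free.

**Step 3**
Reactants: 8 methyl 2-methoxyacetate
Product: 9 (Z)-1,2-dimethoxy-1-[(trimethylsilyl)oxy]ethene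
Conditions: LiN(iPr)2, THF, −78 °C; Me3SiCl, −78 °C to rt
Reagents that add atoms: chlorotrimethylsilane, C[Si](C)(C)Cl
Why: Kinetic ester deprotonation and O-silylation of the chelated lithium enolate is the standard preparation of ketene silyl acetals; the Z isomer is expected to predominate, but either geometry serves.

**Step 4**
Reactants: 7 3-acetyl-6-(2,3-dimethoxyphenyl)-4H-pyran-4-one; 9 (Z)-1,2-dimethoxy-1-[(trimethylsilyl)oxy]ethene
Product: 11 methyl 2-[3-acetyl-6-(2,3-dimethoxyphenyl)-4-oxo-4H-pyran-2-yl]-2-methoxyacetate (racemic), via silyloxy-2H-pyran 10 (not isolated)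
Conditions: Me3SiOSO2CF3 (10 mol %), CH2Cl2, −78 °C; then DDQ (2,3-dichloro-5,6-dicyano-1,4-benzoquinone), −78 °C to rt
Reagents that add atoms: none
Why: Catalytic silylation of the pyranone carbonyl should give a silyloxypyrylium ion that the ketene acetal attacks at C2, the only unsubstituted electrophilic ring carbon and the one activated by both carbonyl groups (Mukaiyama–Michael addition), and hydride abstraction from C2 of silyl dienol ether 10 by DDQ with loss of the silyl group restores the aromatic pyranone; the side-chain centre of 11 is formed as the racemate, which is of no consequence.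

**Step 5**
Reactants: 11 methyl 2-[3-acetyl-6-(2,3-dimethoxyphenyl)-4-oxo-4H-pyran-2-yl]-2-methoxyacetate
Product: 13 2-(2,3-dimethoxyphenyl)-5,7-dihydroxy-8-methoxy-4H-chromen-4-one, via chromenetrione 12 (not isolated)
Conditions: LiN(SiMe3)2 (3.5 equiv), THF, −78 °C to rt; then 1 M HCl
Reagents that add atoms: none
Why: Excess LiN(SiMe3)2 should remove first the C8–H, which is vinylogously acidified by both ketone groups, and then an acetyl proton; the acetyl enolate carbon (C6) adds to the ester carbonyl (C7) and methoxide is expelled. This is an intramolecular Claisen (Dieckmann-type) condensation, the reaction by which poly-β-carbonyl chains are folded into phloroglucinol- and resorcinol-type rings under base. Ring A closes in a 6-(enolendo)-exo-trig mode, and the cyclohexane-1,3-dione 12 so formed is deprotonated and tautomerises at once to the aromatic 5,7-diol, which takes the product out of every equilibrium. No stereocentre is formed, and the racemic C8 centre of 11 is erased on aromatisation. The step needs C- rather than O-acylation and the 8-methoxy rather than the 6-methoxy pattern: an enol lactone from O-acylation would be reopened by lithium methoxide whereas only the C-acylation product aromatises, and the regiochemistry is fixed in 11 because the ester-bearing carbon sits on the pyranone carbon that carries the ring oxygen (future C8a) while the acetyl group sits on the future C4a. A hindered, non-nucleophilic amide base and low temperature are chosen so that the pyranone is not opened at C2 or C6 before ring A has formed, and the 5-OH to C4=O hydrogen bond adds to the driving force.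

**Step 6**
Reactants: 13 2-(2,3-dimethoxyphenyl)-5,7-dihydroxy-8-methoxy-4H-chromen-4-one
Product: 14 2-(2,3-dimethoxyphenyl)-5-hydroxy-7,8-dimethoxy-4H-chromen-4-one (5-hydroxy-2',3',7,8-tetramethoxyflavone)
Conditions: Me2SO4 (1.05 equiv), K2CO3, acetone, reflux
Reagents that add atoms: dimethyl sulfate, COS(=O)(=O)OC
Why: Williamson O-methylation with one equivalent of alkylating agent and a weak base should touch only the more acidic, non-chelated 7-hydroxyl, because the 5-hydroxyl is locked in a hydrogen bond to the C4 carbonyl and is far less nucleophilic.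

**Compound list**

1 | 2,3-dimethoxybenzoic acid | COc1cccc(C(=O)O)c1OC | starting material
2 | 2,2-dimethyl-1,3-dioxane-4,6-dione (Meldrum's acid) | CC1(C)OC(=O)CC(=O)O1 | starting material
3 | 5-[(2,3-dimethoxyphenyl)(hydroxy)methylidene]-2,2-dimethyl-1,3-dioxane-4,6-dione (enol form of the 5-aroyl Meldrum's acid) | COc1cccc(C(O)=C2C(=O)OC(C)(C)OC2=O)c1OC | intermediate
4 | (E)-4-(dimethylamino)but-3-en-2-one | CC(=O)/C=C/N(C)C | starting material
5 | 3-(2,3-dimethoxyphenyl)prop-1-ene-1,3-dione (aroylketene, not isolated) | COc1cccc(C(=O)C=C=O)c1OC | intermediate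
6 | 4-[(dimethylamino)methylidene]-1-(2,3-dimethoxyphenyl)hexane-1,3,5-trione (E/Z not defined, not isolated) | COc1cccc(C(=O)CC(=O)C(=CN(C)C)C(C)=O)c1OC | intermediate
7 | 3-acetyl-6-(2,3-dimethoxyphenyl)-4H-pyran-4-one | COc1cccc(-c2cc(=O)c(C(C)=O)co2)c1OC | intermediate
8 | methyl 2-methoxyacetate | COCC(=O)OC | starting material
9 | (Z)-1,2-dimethoxy-1-[(trimethylsilyl)oxy]ethene | CO/C=C(/OC)O[Si](C)(C)C | intermediate
10 | methyl 2-{3-acetyl-6-(2,3-dimethoxyphenyl)-4-[(trimethylsilyl)oxy]-2H-pyran-2-yl}-2-methoxyacetate (racemic diastereomer mixture, not isolated) | COC(=O)C(OC)C1OC(-c2cccc(OC)c2OC)=CC(O[Si](C)(C)C)=C1C(C)=O | intermediate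
11 | methyl 2-[3-acetyl-6-(2,3-dimethoxyphenyl)-4-oxo-4H-pyran-2-yl]-2-methoxyacetate (racemic) | COC(=O)C(OC)c1oc(-c2cccc(OC)c2OC)cc(=O)c1C(C)=O | intermediate
12 | 2-(2,3-dimethoxyphenyl)-8-methoxy-6H-chromene-4,5,7(8H)-trione (racemic keto tautomer of 13, not isolated) | COc1cccc(-c2cc(=O)c3c(o2)C(OC)C(=O)CC3=O)c1OC | intermediate
13 | 2-(2,3-dimethoxyphenyl)-5,7-dihydroxy-8-methoxy-4H-chromen-4-one | COc1cccc(-c2cc(=O)c3c(O)cc(O)c(OC)c3o2)c1OC | intermediate
14 | 2-(2,3-dimethoxyphenyl)-5-hydroxy-7,8-dimethoxy-4H-chromen-4-one | COc1cccc(-c2cc(=O)c3c(O)cc(OC)c(OC)c3o2)c1OC | target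

**Step count and risks**

Total: 6 steps. Longest linear sequence: 5 steps (steps 1, 2, 4, 5, 6); step 3 prepares the ketene acetal on a side branch.

Steps most likely to fail:

1. Step 4. The 2H-pyran 10 can open by retro-6π electrocyclisation to an acyclic dienone. Hydride abstraction from a dienol ether that is deactivated by the acetyl group may also be slow enough for DDQ to degrade the ketene acetal or the product instead. Fallback (from 7 and 9, back at 11): the addition is run as before but quenched with aqueous NaHCO3, which hydrolyses 10 to the enolised β-diketone methyl 2-[3-acetyl-6-(2,3-dimethoxyphenyl)-4-oxo-3,4-dihydro-2H-pyran-2-yl]-2-methoxyacetate F1; any ring-opened material should re-close by oxa-Michael addition. F1 is selenenylated at C3 (PhSeCl, pyridine, CH2Cl2) to methyl 2-[3-acetyl-6-(2,3-dimethoxyphenyl)-4-oxo-3-(phenylselanyl)-3,4-dihydro-2H-pyran-2-yl]-2-methoxyacetate F2. Oxidation with H2O2 then gives the selenoxide, which should undergo syn-elimination across C2–C3 to 11. Re-aromatisation then rests on α-selenenylation and selenoxide elimination of an isolated 1,3-dicarbonyl compound instead of hydride abstraction.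

2. Step 5. Lithium methoxide or the amide base may open the pyranone by conjugate attack at C2 or C6, or the substrate may rest as the extended C8 enolate whose ester is too poor an electrophile, so that ring A does not close. Fallback (from 1, back at 14): ring A is taken from a preformed arene. Acid 1 is esterified (N,N'-dicyclohexylcarbodiimide, 4-(dimethylamino)pyridine, CH2Cl2) with commercially available 1-(2-hydroxy-3,4,6-trimethoxyphenyl)ethan-1-one F3 to give 2-acetyl-3,5,6-trimethoxyphenyl 2,3-dimethoxybenzoate F4. Baker–Venkataraman rearrangement (KOH, pyridine, 50 °C) should give 1-(2,3-dimethoxyphenyl)-3-(2-hydroxy-3,4,6-trimethoxyphenyl)propane-1,3-dione F5. Cyclodehydration (H2SO4, CH3CO2H) should give 2-(2,3-dimethoxyphenyl)-5,7,8-trimethoxy-4H-chromen-4-one F6. Chelation-directed cleavage of the 5-methyl ether alone with BCl3 (CH2Cl2, −78 to 0 °C) then leads to 14.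

3. Step 2. The dimethylamine released can intercept ketene 5 as an amide or re-add to C2 of 7 and reopen the ring, and 5 can dimerise when trapping is slow. Fallback (from 1, back at 7): acid 1 is converted into 2,3-dimethoxybenzoyl chloride F7 ((COCl)2, catalytic N,N-dimethylformamide, CH2Cl2). 3-[(Dimethylamino)methylidene]pentane-2,4-dione F8 (commercially available, or from pentane-2,4-dione and N,N-dimethylformamide dimethyl acetal) is deprotonated at an acetyl methyl group with LiN(SiMe3)2 (THF, −78 °C) and C-aroylated with F7 to give the same enaminotrione 6, which HCl should close to 7. Because F8 is symmetric no regiochemical question arises, and no free ketene is involved.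

**Further compounds**

F1 | step 4 | methyl 2-[3-acetyl-6-(2,3-dimethoxyphenyl)-4-oxo-3,4-dihydro-2H-pyran-2-yl]-2-methoxyacetate (diastereomer mixture) | COC(=O)C(OC)C1OC(-c2cccc(OC)c2OC)=CC(=O)C1C(C)=O
F2 | step 4 | methyl 2-[3-acetyl-6-(2,3-dimethoxyphenyl)-4-oxo-3-(phenylselanyl)-3,4-dihydro-2H-pyran-2-yl]-2-methoxyacetate (diastereomer mixture) | COC(=O)C(OC)C1OC(-c2cccc(OC)c2OC)=CC(=O)C1([Se]c3ccccc3)C(C)=O
F3 | step 5 | 1-(2-hydroxy-3,4,6-trimethoxyphenyl)ethan-1-one | CC(=O)c1c(O)c(OC)c(OC)cc1OC
F4 | step 5 | 2-acetyl-3,5,6-trimethoxyphenyl 2,3-dimethoxybenzoate | CC(=O)c1c(OC(=O)c2cccc(OC)c2OC)c(OC)c(OC)cc1OC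
F5 | step 5 | 1-(2,3-dimethoxyphenyl)-3-(2-hydroxy-3,4,6-trimethoxyphenyl)propane-1,3-dione | COc1cccc(C(=O)CC(=O)c2c(O)c(OC)c(OC)cc2OC)c1OC
F6 | step 5 | 2-(2,3-dimethoxyphenyl)-5,7,8-trimethoxy-4H-chromen-4-one | COc1cccc(-c2cc(=O)c3c(OC)cc(OC)c(OC)c3o2)c1OC
F7 | step 2 | 2,3-dimethoxybenzoyl chloride | COc1cccc(C(Cl)=O)c1OC
F8 | step 2 | 3-[(dimethylamino)methylidene]pentane-2,4-dione | CC(=O)C(=CN(C)C)C(C)=O
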